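1. Beside this flask stands a neighbour, the same flask but with 2.2 M of incoming ligand, and I wanted one rule for both before I saw either result.

starting complex 0.58 M; incoming ligand 0.551 M; time 15 d

    starting complex + incoming ligand ⇌ leaving ligand + complex with one exchanged (K1 = 0.68, k1 = 0.031 M⁻¹ h⁻¹)
    complex with one exchanged + incoming ligand ⇌ leaving ligand + complex with two exchanged (K2 = 0.84, k2 = 0.073 M⁻¹ h⁻¹)
    starting complex ⇌ dormant form (K3 = 1.3, k3 = 0.78 h⁻¹)
    complex with two exchanged ⇌ isomer of the product (K4 = 0.33, k4 = 0.030 h⁻¹)

* which holds at 15 d: what has brought the reaction to rest, or that it has not come to rest (the incoming ligand has run out first / it is still moving / forward and back rates have come level / all of the starting complex has reacted)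
* how much of the starting complex has reacted by 15 d
* how much complex with two exchanged there is at 15 d, in percent of the starting complex charged

- what has gone from starting complex into another species counts as reacted, even if it can come back
- the reaction counts as stopped when no species that holds the starting complex changes by six tenths of a point or more over the second half of the time
- run time (flask): 15 d

2. In this flask at the start, the forward rate from starting complex to the dormant form was 46 times the forward rate into the first exchange. The bench rule for such a gap is a pre-equilibrium: I let the pair of starting complex and dormant form keep its balance and treated it as one pool that the first exchange draws on.

3. I named the free share, the part of that pool standing as starting complex. From the dormant step's constant 1.3, it was 43.5%.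

4. Reacted material was then the whole charge less the free share of what had not been exchanged. With the pair balanced and nothing yet counted as exchanged, the rule put this flask at 56.5% reacted, and I took that estimate as my floor.

5. The rule had two borders. It could not hold before the pair had relaxed, with a half-life of 0.502 h. It also needed the rate ratio to stay above one, and the neighbour's ratio at the start was 11.4.

6. With incoming ligand as charged, the pool's forward half-life through the first exchange in this flask was 3.89 d, shorter than 15 d, so I expected that exchange to be near rest by the end. My reckoning stopped at the floor.

7. The forecast went further, to a full balance: forward and back rates have come level, 71% reacted and 12.6% complex with two exchanged, holding that “the system should be at equilibrium well before the second half ends”.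

8. The simulation gave forward and back rates have come level, 71.3% reacted and 12.6% complex with two exchanged. In this flask the forward half-life of starting complex by the first exchange was 3.6 d at 15.0 d, short against 15 d, and the largest shift over the second half was 0.3 percentage points. Its pool then read a free share of 43.5%, and with 33.9% of the charge exchanged the rule gave 71.2% reacted. In the neighbour with 2.2 M of incoming ligand, the free share read 43.5% and 86.6% had reacted.

Its constants are those of an exercise; the run is a simulation.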